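**Plan**

- Retrosynthesis: (a) O‑dealkylation and C2/C2′ inversion lead back to the cis,cis‑bis(dihydrobenzofuran) 17. (b) Both furan C2–C3 bonds are cut at once (two carbene C–H insertions) to the acyclic, achiral bis(hydrazone) 15, and from there to diketone 14. (c) The two aryl–C(O) bonds are cut to stilbene bromide 6, bromo aldehyde 8 and 3,5‑dimethoxybenzaldehyde; 6 and 8 both come from one resorcinol aldehyde 2.
- Forward: the chain ring A–C–ring B–C–ring C is joined by two aryllithium/aldehyde additions and oxidised to the diketone. Both dihydrofuran rings then close in a single operation.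
- Enabling feature: in each dihydrobenzofuran, C3 sits on C3a, the resorcinol carbon between the two oxygenated carbons C7a (O1) and C4 (OH), and the ring's only other substituent (C6) is para to C3a. In the open precursor the two ortho ethers are therefore homotopic. C2 carries a 4‑hydroxyphenyl (ring 1) or 2,4‑dihydroxyphenyl (ring 2) group, which is the skeleton of a PMB or DMB group. The benzyl‑type ether on the resorcinol oxygens is thus protecting group and source of C2 plus its aryl at once.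
- Stereochemistry: C3 and C3′ (both R) come from one chiral Rh(II) catalyst acting twice. C2 and C2′ are set afterwards by acid equilibration through reversible C2–O ionisation to the 2,3‑trans rings, giving (2R,3R,2′R,3′R).

Key step: step 9

Assumptions: (i) Rh2(R‑PTAD)4 is taken to deliver the 3R/3′R sense; if a model mono‑hydrazone shows the opposite sense, Rh2(S‑PTAD)4 is used with no other change. (ii) The carbinol centres of 10 and 13 and the C=N geometry of 15 are irrelevant and carried as mixtures.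

**Route**

Step 1
Reactants: 1 4‑bromo‑3,5‑dimethoxybenzaldehyde
Product: 2 4‑bromo‑3,5‑dihydroxybenzaldehyde
Conditions: BBr3, CH2Cl2, −78 °C → rt; H2O
Reagents that add atoms: none
Why: Lewis‑acid O‑demethylation of aryl methyl ethers with BBr3, which the aldehyde and aryl bromide should tolerate, gives the symmetric resorcinol used by both branches.

Step 2
Reactants: 2 4‑bromo‑3,5‑dihydroxybenzaldehyde; 3 4‑methoxybenzyl chloride
Product: 4 4‑bromo‑3,5‑bis[(4‑methoxybenzyl)oxy]benzaldehyde
Conditions: K2CO3, n‑Bu4NI (cat.), DMF, 60 °C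
Reagents that add atoms: 4‑methoxybenzyl chloride, COc1ccc(CCl)cc1
Why: Williamson etherification of both equivalent phenols, with no selectivity issue and the non‑enolisable aldehyde untouched.

Step 3
Reactants: 4 4‑bromo‑3,5‑bis[(4‑methoxybenzyl)oxy]benzaldehyde; 5 diethyl (4‑methoxybenzyl)phosphonate
Product: 6 2‑bromo‑1,3‑bis[(4‑methoxybenzyl)oxy]‑5‑[(E)‑2‑(4‑methoxyphenyl)ethenyl]benzene
Conditions: KOtBu, THF, 0 °C → rt
Reagents that add atoms: diethyl (4‑methoxybenzyl)phosphonate, CCOP(=O)(Cc1ccc(OC)cc1)OCC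
Why: Horner–Wadsworth–Emmons olefination of an aromatic aldehyde with a benzylphosphonate should give the E‑stilbene under thermodynamic control of the elimination.

Step 4
Reactants: 2 4‑bromo‑3,5‑dihydroxybenzaldehyde; 7 2,4‑dimethoxybenzyl alcohol
Product: 8 4‑bromo‑3,5‑bis[(2,4‑dimethoxybenzyl)oxy]benzaldehyde
Conditions: PPh3, DIAD, THF, 0 °C → rt
Reagents that add atoms: 2,4‑dimethoxybenzyl alcohol, COc1ccc(CO)c(OC)c1
Why: Mitsunobu etherification of the acidic ortho‑bromophenols installs both DMB ethers without the unstable 2,4‑dimethoxybenzyl halide.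

Step 5
Reactants: 6 2‑bromo‑1,3‑bis[(4‑methoxybenzyl)oxy]‑5‑[(E)‑2‑(4‑methoxyphenyl)ethenyl]benzene; 8 4‑bromo‑3,5‑bis[(2,4‑dimethoxybenzyl)oxy]benzaldehyde
Product: 10 [4‑bromo‑3,5‑bis[(2,4‑dimethoxybenzyl)oxy]phenyl]{2,6‑bis[(4‑methoxybenzyl)oxy]‑4‑[(E)‑2‑(4‑methoxyphenyl)ethenyl]phenyl}methanol (racemic), via aryllithium 9 (not isolated)
Conditions: 6, n‑BuLi, THF, −78 °C; cannulate into 8, THF, −78 °C; H2O
Reagents that add atoms: compound 8, O=Cc1cc(OCc2ccc(OC)cc2OC)c(Br)c(OCc2ccc(OC)cc2OC)c1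
Why: Br–Li exchange at −78 °C should outrun stilbene carbolithiation and benzylic deprotonation, and inverse addition lets the 2,6‑dialkoxyaryllithium add to the unhindered aldehyde faster than it exchanges with the bromide of 8 (aryllithium 1,2‑addition; the new carbinol centre is removed in step 7).

Step 6
Reactants: 10 the bromo carbinol of step 5; 11 3,5‑dimethoxybenzaldehyde
Product: 13 {2,6‑bis[(2,4‑dimethoxybenzyl)oxy]‑4‑[hydroxy{2,6‑bis[(4‑methoxybenzyl)oxy]‑4‑[(E)‑2‑(4‑methoxyphenyl)ethenyl]phenyl}methyl]phenyl}(3,5‑dimethoxyphenyl)methanol (diastereomer mixture), via O,C‑dilithio species 12 (not isolated)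
Conditions: n‑BuLi (2.1 equiv), THF, −78 °C; then 11; H2O
Reagents that add atoms: 3,5‑dimethoxybenzaldehyde, COc1cc(C=O)cc(OC)c1
Why: the first equivalent of n‑BuLi turns the carbinol into its alkoxide (self‑protection), the second performs Br–Li exchange at the bromide flanked by two ether oxygens, and the resulting aryllithium adds to the aldehyde (aryllithium 1,2‑addition).

Step 7
Reactants: 13 the diol of step 6
Product: 14 {2,6‑bis[(2,4‑dimethoxybenzyl)oxy]‑4‑{2,6‑bis[(4‑methoxybenzyl)oxy]‑4‑[(E)‑2‑(4‑methoxyphenyl)ethenyl]benzoyl}phenyl}(3,5‑dimethoxyphenyl)methanone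
Conditions: Dess–Martin periodinane, CH2Cl2, rt
Reagents that add atoms: none
Why: Dess–Martin oxidation converts both hindered diaryl carbinols to diaryl ketones under near‑neutral conditions that the stilbene and the PMB/DMB ethers should survive.

Step 8
Reactants: 14 the diketone of step 7
Product: 15 bis(hydrazone) of 14 (both C=O replaced by C=N–NH2; C=N isomer mixture)
Conditions: N2H4 (anhydrous, excess), AcOH (cat.), n‑BuOH, 110 °C, Ar, sealed tube
Reagents that add atoms: hydrazine, NN
Why: forced condensation of the small nucleophile hydrazine with both twisted 2,6‑dialkoxybenzophenone carbonyls gives the N‑unsubstituted hydrazones, with excess hydrazine suppressing azine formation and exclusion of air preventing diimide reduction of the stilbene.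

Step 9
Reactants: 15 the bis(hydrazone) of step 8
Product: 17 (2S,3R)‑3‑[(2S,3R)‑4‑[(2,4‑dimethoxybenzyl)oxy]‑2‑(2,4‑dimethoxyphenyl)‑3‑(3,5‑dimethoxyphenyl)‑2,3‑dihydro‑1‑benzofuran‑6‑yl]‑4‑[(4‑methoxybenzyl)oxy]‑2‑(4‑methoxyphenyl)‑6‑[(E)‑2‑(4‑methoxyphenyl)ethenyl]‑2,3‑dihydro‑1‑benzofuran (both rings 2,3‑cis), via bis(diazo) compound 16 (not isolated)
Conditions: MnO2, CH2Cl2, 0 °C, filter; slow addition to Rh2(R‑PTAD)4 (2 mol %), CH2Cl2, 0 °C → rt, dark
Reagents that add atoms: none
Why: MnO2 dehydrogenates both hydrazones to the bis(diaryldiazomethane) 16, and the Rh(II) carboxylate extrudes N2 from each to give a donor/donor (diaryl) rhodium carbene that inserts into a benzylic C–H bond of an ortho OCH2Ar group through a five‑centre hydride‑shift/C–C‑forming transition state. The closest known reaction type is the enantioselective Rh2(PTAD)4‑catalysed C–H insertion of carbenes from 2‑(benzyloxy)benzophenone hydrazones, which gives cis‑2,3‑diaryl‑2,3‑dihydrobenzofurans; here it runs twice in one molecule. Each dihydrofuran ring is closed by formation of its C2–C3 bond in a 1,5‑C–H insertion (five‑membered ring; O1–C2 and C3–C3a are already in place). C3 and C3′ are set by the catalyst, which selects the carbene face that receives the hydrogen; C2 and C2′ follow from the compact cis‑selective insertion geometry and are corrected in step 10; because both carbenes meet the same catalyst sense, both rings should get the same configuration, and material of the minor sense is largely diverted into a separable diastereomer. Site selectivity is secured by the substrate: each carbene can reach only the C–H bonds of the two homotopic ortho OCH2Ar groups on the ring twisted out of the carbene plane (either gives the same product), while the meta ethers, the methoxy groups and the stilbene para to the carbene‑bearing carbon are out of reach. The step also needs insertion to outrun intermolecular carbene/diazo coupling, which slow addition at high dilution and the attenuated electrophilicity of diaryl carbenes should provide.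

Step 10
Reactants: 17 the cis,cis‑bis(dihydrobenzofuran) of step 9
Product: 18 (2R,3R)‑3‑[(2R,3R)‑2‑(2,4‑dimethoxyphenyl)‑3‑(3,5‑dimethoxyphenyl)‑4‑hydroxy‑2,3‑dihydro‑1‑benzofuran‑6‑yl]‑2‑(4‑methoxyphenyl)‑6‑[(E)‑2‑(4‑methoxyphenyl)ethenyl]‑2,3‑dihydro‑1‑benzofuran‑4‑ol (both rings 2,3‑trans)
Conditions: TFA (5 % v/v), C6HMe5 (10 equiv), CH2Cl2, 0 °C, dark
Reagents that add atoms: none
Why: acidolysis of the spectator PMB and DMB aryl ethers with Friedel–Crafts capture of the benzyl cations by pentamethylbenzene also ionises the C2–O bonds (themselves secondary 4‑methoxybenzyl and 2,4‑dimethoxybenzyl aryl ethers) reversibly, and fast 5‑exo return of the phenol at low temperature should deliver the thermodynamically preferred 2,3‑trans rings, inverting C2/C2′ while C3/C3′ stay fixed (reclosure onto either flanking oxygen gives the same compound by the ring symmetry).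

Step 11
Reactants: 18 the trans,trans‑diphenol of step 10
Product: 19 CNP0118407.2, (2R,3R)‑3‑[(2R,3R)‑2‑(2,4‑dihydroxyphenyl)‑3‑(3,5‑dihydroxyphenyl)‑4‑hydroxy‑2,3‑dihydro‑1‑benzofuran‑6‑yl]‑2‑(4‑hydroxyphenyl)‑6‑[(E)‑2‑(4‑hydroxyphenyl)ethenyl]‑2,3‑dihydro‑1‑benzofuran‑4‑ol
Conditions: BBr3 (excess), CH2Cl2, −78 °C → rt, dark; MeOH, H2O
Reagents that add atoms: none
Why: exhaustive BBr3 demethylation of the six aryl methyl ethers, in which the trans rings are the thermodynamic sink of any re‑ionisation at C2 and the stilbene, being para to C3a, cannot reach a transient C2 cation intramolecularly.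

**Compound list**

1 | 4‑bromo‑3,5‑dimethoxybenzaldehyde | COc1cc(C=O)cc(OC)c1Br | starting material
2 | 4‑bromo‑3,5‑dihydroxybenzaldehyde | O=Cc1cc(O)c(Br)c(O)c1 | intermediate
3 | 4‑methoxybenzyl chloride | COc1ccc(CCl)cc1 | starting material
4 | 4‑bromo‑3,5‑bis[(4‑methoxybenzyl)oxy]benzaldehyde | O=Cc1cc(OCc2ccc(OC)cc2)c(Br)c(OCc2ccc(OC)cc2)c1 | intermediate
5 | diethyl (4‑methoxybenzyl)phosphonate | CCOP(=O)(Cc1ccc(OC)cc1)OCC | starting material
6 | 2‑bromo‑1,3‑bis[(4‑methoxybenzyl)oxy]‑5‑[(E)‑2‑(4‑methoxyphenyl)ethenyl]benzene | COc1ccc(/C=C/c2cc(OCc3ccc(OC)cc3)c(Br)c(OCc3ccc(OC)cc3)c2)cc1 | intermediate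
7 | 2,4‑dimethoxybenzyl alcohol | COc1ccc(CO)c(OC)c1 | starting material
8 | 4‑bromo‑3,5‑bis[(2,4‑dimethoxybenzyl)oxy]benzaldehyde | O=Cc1cc(OCc2ccc(OC)cc2OC)c(Br)c(OCc2ccc(OC)cc2OC)c1 | intermediate
9 | {2,6‑bis[(4‑methoxybenzyl)oxy]‑4‑[(E)‑2‑(4‑methoxyphenyl)ethenyl]phenyl}lithium | COc1ccc(/C=C/c2cc(OCc3ccc(OC)cc3)c([Li])c(OCc3ccc(OC)cc3)c2)cc1 | intermediate
10 | bromo carbinol (racemic): ring A(2,6‑di‑OPMB, 4‑styryl)–CH(OH)–ring B(3,5‑di‑ODMB, 4‑Br) | COc1ccc(/C=C/c2cc(OCc3ccc(OC)cc3)c(C(O)c3cc(OCc4ccc(OC)cc4OC)c(Br)c(OCc4ccc(OC)cc4OC)c3)c(OCc3ccc(OC)cc3)c2)cc1 | intermediate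
11 | 3,5‑dimethoxybenzaldehyde | COc1cc(C=O)cc(OC)c1 | starting material
12 | O,C‑dilithio species (lithium alkoxide of 10 with Li in place of Br) | COc1ccc(/C=C/c2cc(OCc3ccc(OC)cc3)c(C(O[Li])c3cc(OCc4ccc(OC)cc4OC)c([Li])c(OCc4ccc(OC)cc4OC)c3)c(OCc3ccc(OC)cc3)c2)cc1 | intermediate
13 | diol (diastereomer mixture): 10 with Br replaced by CH(OH)(3,5‑dimethoxyphenyl) | COc1ccc(/C=C/c2cc(OCc3ccc(OC)cc3)c(C(O)c3cc(OCc4ccc(OC)cc4OC)c(C(O)c4cc(OC)cc(OC)c4)c(OCc4ccc(OC)cc4OC)c3)c(OCc3ccc(OC)cc3)c2)cc1 | intermediate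
14 | diketone: both carbinols of 13 as C=O | COc1ccc(/C=C/c2cc(OCc3ccc(OC)cc3)c(C(=O)c3cc(OCc4ccc(OC)cc4OC)c(C(=O)c4cc(OC)cc(OC)c4)c(OCc4ccc(OC)cc4OC)c3)c(OCc3ccc(OC)cc3)c2)cc1 | intermediate
15 | bis(hydrazone) of 14 | COc1ccc(/C=C/c2cc(OCc3ccc(OC)cc3)c(C(=NN)c3cc(OCc4ccc(OC)cc4OC)c(C(=NN)c4cc(OC)cc(OC)c4)c(OCc4ccc(OC)cc4OC)c3)c(OCc3ccc(OC)cc3)c2)cc1 | intermediate
16 | bis(diazo) compound: both C=N–NH2 of 15 as C=N2 | COc1ccc(/C=C/c2cc(OCc3ccc(OC)cc3)c(C(=[N+]=[N-])c3cc(OCc4ccc(OC)cc4OC)c(C(=[N+]=[N-])c4cc(OC)cc(OC)c4)c(OCc4ccc(OC)cc4OC)c3)c(OCc3ccc(OC)cc3)c2)cc1 | intermediate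
17 | (2S,3R,2′S,3′R) cis,cis‑bis(dihydrobenzofuran) with 4‑OPMB, 4′‑ODMB and six OMe | COc1ccc(/C=C/c2cc(OCc4ccc(OC)cc4)c3c(c2)O[C@H](c2ccc(OC)cc2)[C@@H]3c2cc(OCc4ccc(OC)cc4OC)c3c(c2)O[C@H](c2ccc(OC)cc2OC)[C@@H]3c2cc(OC)cc(OC)c2)cc1 | intermediate
18 | (2R,3R,2′R,3′R) trans,trans‑bis(dihydrobenzofuran)‑4,4′‑diol hexamethyl ether | COc1ccc(/C=C/c2cc(O)c3c(c2)O[C@@H](c2ccc(OC)cc2)[C@@H]3c2cc(O)c3c(c2)O[C@@H](c2ccc(OC)cc2OC)[C@@H]3c2cc(OC)cc(OC)c2)cc1 | intermediate
19 | CNP0118407.2 | Oc1ccc(/C=C/c2cc(O)c3c(c2)O[C@@H](c2ccc(O)cc2)[C@@H]3c2cc(O)c3c(c2)O[C@@H](c2ccc(O)cc2O)[C@@H]3c2cc(O)cc(O)c2)cc1 | target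

**Step count**

Total steps: 11. Longest linear sequence: 10 (steps 1, 2, 3, 5, 6, 7, 8, 9, 10, 11).

**Steps most likely to fail**

1. Step 9. The catalyst may discriminate the two carbene faces poorly, because the twisted 2,6‑bis(arylmethoxy)aryl ring presents a reactive OCH2Ar group on each face, so the two‑ring product would spread over stereoisomers. Fallback (stereochemistry from separation instead of catalyst control): setting out from 15, the same MnO2 oxidation followed by an achiral, bulky dirhodium catalyst such as Rh2(O2CCPh3)4 should give the stereo‑random bis(dihydrobenzofuran) F1. Treatment with TFA/pentamethylbenzene as in step 10 should converge every ring to 2,3‑trans and give the all‑trans stereoisomer mixture F2 (two racemic diastereomers). The like diastereomer is separated on silica and resolved by preparative chromatography on a polysaccharide chiral stationary phase, which comes back to the route at 18.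

2. Step 8. Condensation at the two twisted, di‑ortho‑alkoxy‑shielded carbonyl groups may stay incomplete, and prolonged heating with hydrazine may reduce the stilbene through adventitious diimide. Fallback (the hindered C=O is never made; the carbene carbons come from nitriles): setting out from 8, one‑flask oxidative amination (I2, aqueous NH3, THF) should give 4‑bromo‑3,5‑bis[(2,4‑dimethoxybenzyl)oxy]benzonitrile F3. Aryllithium 9 (from 6) adds to F3 to give, after methanol quench, the bromo N–H ketimine F4. n‑BuLi (2 equiv; N‑lithiation, then Br–Li exchange) and 3,5‑dimethoxybenzonitrile then give the bis(N–H ketimine) F5. Transimination of F5 with hydrazine hydrate and catalytic AcOH in ethanol at mild temperature, a much easier exchange at an iminium carbon, comes back to the route at 15.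

3. Step 10. The released benzyl cations may be captured by the electron‑rich rings, the stilbene may be protonated, and β‑proton loss from the ring‑opened C2 cation would erode C3 under Brønsted acid. Fallback (no benzyl cation is generated): setting out from 17, the spectator ethers are cleaved by SN2 attack of a thiolate at the benzylic carbon (NaSEt, DMF, about 80 °C), which should give the cis,cis‑diphenol hexamethyl ether F6. F6 is then taken directly into the BBr3 conditions of step 11, where the Lewis‑acid‑mediated cis‑to‑trans inversion of 2‑aryl‑dihydrobenzofurans accompanies demethylation, and the route is rejoined at 19.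

**Further compounds**

F1 | step 9 | stereoisomer mixture of 17 (ring stereocentres undefined) | COc1ccc(/C=C/c2cc(OCc4ccc(OC)cc4)c3c(c2)OC(c2ccc(OC)cc2)C3c2cc(OCc4ccc(OC)cc4OC)c3c(c2)OC(c2ccc(OC)cc2OC)C3c2cc(OC)cc(OC)c2)cc1
F2 | step 9 | all‑trans stereoisomer mixture of 18 (two racemic diastereomers) | COc1ccc(/C=C/c2cc(O)c3c(c2)OC(c2ccc(OC)cc2)C3c2cc(O)c3c(c2)OC(c2ccc(OC)cc2OC)C3c2cc(OC)cc(OC)c2)cc1
F3 | step 8 | 4‑bromo‑3,5‑bis[(2,4‑dimethoxybenzyl)oxy]benzonitrile | N#Cc1cc(OCc2ccc(OC)cc2OC)c(Br)c(OCc2ccc(OC)cc2OC)c1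
F4 | step 8 | bromo N–H ketimine: ring A(2,6‑di‑OPMB, 4‑styryl)–C(=NH)–ring B(3,5‑di‑ODMB, 4‑Br) | COc1ccc(/C=C/c2cc(OCc3ccc(OC)cc3)c(C(=N)c3cc(OCc4ccc(OC)cc4OC)c(Br)c(OCc4ccc(OC)cc4OC)c3)c(OCc3ccc(OC)cc3)c2)cc1
F5 | step 8 | bis(N–H ketimine) corresponding to diketone 14 | COc1ccc(/C=C/c2cc(OCc3ccc(OC)cc3)c(C(=N)c3cc(OCc4ccc(OC)cc4OC)c(C(=N)c4cc(OC)cc(OC)c4)c(OCc4ccc(OC)cc4OC)c3)c(OCc3ccc(OC)cc3)c2)cc1
F6 | step 10 | (2S,3R,2′S,3′R) cis,cis‑bis(dihydrobenzofuran)‑4,4′‑diol hexamethyl ether | COc1ccc(/C=C/c2cc(O)c3c(c2)O[C@H](c2ccc(OC)cc2)[C@@H]3c2cc(O)c3c(c2)O[C@H](c2ccc(OC)cc2OC)[C@@H]3c2cc(OC)cc(OC)c2)cc1
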